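**Retrosynthetic overview**
1. 25 ⇐ tetraol 24 (MnO2 on the only allylic CH2OH) ⇐ 23 (desilylation) ⇐ 22 (LiAlH4) ⇐ ketone 21 (methyl addition sets C10).
2. The (16Z)-triene of 21 comes from a Julia–Kocienski union of enal 17 with geranyl benzothiazolyl sulfone 20; 17 comes from cross-metathesis of butenyl keto ester 15 with methacrolein.
3. The only ring is closed the way the cyclase closes it: a C6 allyl cation (from allylic alcohol 14) is captured by the C10=C11 π bond (enol of the β-keto ester), forming C6–C11 with C10 kept oxygenated; one chiral-acid step sets C6 and C11.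
4. 14 ⇐ Nozaki–Hiyama–Kishi coupling of vinyl iodide 9 with aldehyde 12; 9 ⇐ crossed Claisen of iodo acid 6 with methyl hex-5-enoate; the (Z)-tetrasubstituted olefin of 6 ⇐ anti-carbomagnesiation/iodination of alkynol 2.
5. Ring order: one six-membered ring (C6–C7–C8–C9–C10–C11), formed in step 8 of 16.

Locants in the Why lines follow iridal numbering: C1 = CHO carbon, C2 = its α-carbon (C25 methyl), C3–C5 = hydroxypropyl chain (C3 bears OH), C6 = ring CH, C7 = ring sp2 carbon, C8 and C9 = ring CH2, C10 = C(OH)CH3, C11 = quaternary carbon, C12–C24 = side chain, C26 = CH2OH.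

Assumption: which antipode of the step 8 catalyst gives the (1R,6R) series cannot be predicted; the one that delivers 15 is used, as settled by the first run.

**Route**

Step 1
Reactants: 1 pent-4-ynoic acid
Product: 2 6-hydroxyhex-4-ynoic acid
Conditions: LiN(i-Pr)2 (2.2 equiv), THF, −78 → 0 °C; (CH2O)n, 0 °C → rt; aq. HCl
Reagents that add atoms: formaldehyde (as paraformaldehyde), C=O
Why: Hydroxymethylation of the carboxylate/acetylide dianion (acetylide addition to formaldehyde); no stereocenter is formed.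

Step 2
Reactants: 2 6-hydroxyhex-4-ynoic acid
Product: 4 (4Z)-6-hydroxy-4-iodo-5-methylhex-4-enoic acid, via alkenylmagnesium bromide 3 (not isolated)
Conditions: MeMgBr (4.5 equiv), CuI (20 mol %), THF, 0 → 40 °C; then I2, −40 → 0 °C; aq. HCl/Na2S2O3
Reagents that add atoms: methylmagnesium bromide, C[Mg]Br; iodine, II
Why: Copper-catalysed anti-carbomagnesiation of a propargylic alkoxide (Duboudin–Jousseaume type) puts methyl on the carbon next to CH2O and holds magnesium cis to oxygen, and iodinolysis with retention fixes the tetrasubstituted olefin (later C1 cis to C6, C25 methyl cis to C8).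

Step 3
Reactants: 4 (4Z)-6-hydroxy-4-iodo-5-methylhex-4-enoic acid
Product: 6 (4Z)-6-[(tert-butyldiphenylsilyl)oxy]-4-iodo-5-methylhex-4-enoic acid, via silyl ester 5 (not isolated)
Conditions: TBDPSCl (2.2 equiv), imidazole, DMF, rt; then K2CO3, MeOH/H2O, rt
Reagents that add atoms: tert-butyl(chloro)diphenylsilane, CC(C)(C)[Si](Cl)(c1ccccc1)c1ccccc1
Why: Silylation of alcohol and acid followed by selective hydrolysis of the labile silyl ester; a silyl ether is chosen at C1 because, unlike an ester, it cannot engage the later allyl cation by neighbouring-group participation and scramble the olefin geometry.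

Step 4
Reactants: 6 (4Z)-6-[(tert-butyldiphenylsilyl)oxy]-4-iodo-5-methylhex-4-enoic acid; 7 methyl hex-5-enoate
Product: 9 methyl (6Z)-2-(but-3-en-1-yl)-8-[(tert-butyldiphenylsilyl)oxy]-6-iodo-7-methyl-3-oxooct-6-enoate (racemic at C2), via acyl imidazolide 8 (not isolated)
Conditions: CDI (1.1 equiv), THF, rt; then added to 7/LiN(i-Pr)2 (2.2 equiv each), THF, −78 °C
Reagents that add atoms: none
Why: Crossed Claisen acylation of the ester enolate by the acyl imidazolide gives the β-keto ester (C10 ketone, C11, C26 ester); its α-stereocenter is left racemic because step 8 erases it.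

Step 5
Reactants: 10 butane-1,4-diol
Product: 11 4-hydroxybutyl pivalate
Conditions: PivCl (0.3 equiv), pyridine, CH2Cl2, 0 °C (diol in excess)
Reagents that add atoms: pivaloyl chloride, CC(C)(C)C(=O)Cl
Why: Statistical monoacylation of a cheap symmetrical diol used in excess.

Step 6
Reactants: 11 4-hydroxybutyl pivalate
Product: 12 4-oxobutyl pivalate
Conditions: TEMPO (10 mol %), PhI(OAc)2 (1.1 equiv), CH2Cl2, rt
Reagents that add atoms: none
Why: Oxoammonium (TEMPO) oxidation stops cleanly at the aldehyde.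

Step 7
Reactants: 9 vinyl iodide β-keto ester; 12 4-oxobutyl pivalate
Product: 14 methyl (6Z)-2-(but-3-en-1-yl)-6-{1-[(tert-butyldiphenylsilyl)oxy]propan-2-ylidene}-7-hydroxy-3-oxo-10-(pivaloyloxy)decanoate (mixture at C2 and C7), via alkenylchromium dichloride 13 (not isolated)
Conditions: CrCl2 (5 equiv), NiCl2 (2 mol %), DMSO, rt; aq. NH4Cl
Reagents that add atoms: none
Why: Nozaki–Hiyama–Kishi coupling: the alkenylchromium species adds only to the aldehyde (ketone, esters and the acidic α-H are tolerated) with retention of olefin geometry; the new carbinol center is formed unselectively and is erased in step 8.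

Step 8
Reactants: 14 allylic alcohol β-keto ester
Product: 15 methyl (1R,6R,5Z)-1-(but-3-en-1-yl)-5-{1-[(tert-butyldiphenylsilyl)oxy]propan-2-ylidene}-2-oxo-6-[3-(pivaloyloxy)propyl]cyclohexane-1-carboxylate
Conditions: 3,3′-bis(2,4,6-triisopropylphenyl)-1,1′-binaphthalene-2,2′-diyl N-triflylphosphoramide (10 mol %, enantiomer giving the (1R,6R) keto ester), toluene, 5 Å MS, 0 °C → rt
Reagents that add atoms: none
Why: Proposed new method: the acid protonates the allylic alcohol, water leaves, and the C6–C7–C2 allyl cation (CH2OSi fixed cis to C6, the C5 chain in the unhindered outside position to avoid A(1,3) strain) is held as an ion pair by the chiral phosphoramidate, which also hydrogen-bonds the enol OH; the enol C10=C11 π bond attacks C6 rather than C2 (which would join two quaternary carbons) through a chair in which the outside C5 chain and the butenyl group (cis to C9 in the chelated enol) are trans-diaxial and CO2Me is equatorial, so C6 and C11 are set together with the C5 chain cis to CO2Me, the catalyst pocket choosing the enantiotopic face pair; both stereocenters of 14 are destroyed on the way (stereoconvergent) and reversible O-alkylation funnels to the C–C product; closest known reaction types are chiral phosphoric acid or N-triflylphosphoramide-catalysed SN1 alkylations of β-keto ester enols by cations generated from alcohols, acid-catalysed dehydrative allylation of 1,3-dicarbonyls, and cation–olefin cyclisation.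

Step 9
Reactants: 15 butenyl keto ester; 16 methacrolein
Product: 17 methyl (1R,6R,5Z)-5-{1-[(tert-butyldiphenylsilyl)oxy]propan-2-ylidene}-1-[(3E)-4-methyl-5-oxopent-3-en-1-yl]-2-oxo-6-[3-(pivaloyloxy)propyl]cyclohexane-1-carboxylate
Conditions: second-generation Hoveyda–Grubbs catalyst, RuCl2(SIMes)(=CH–C6H4-2-O-i-Pr) (5 mol %), 16 (10 equiv), CH2Cl2, 40 °C
Reagents that add atoms: none
Why: Olefin cross-metathesis of the only monosubstituted olefin with methacrolein gives the (E)-trisubstituted enal under thermodynamic control; the tetrasubstituted olefin is inert.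

Step 10
Reactants: 18 geraniol
Product: 19 2-{[(2E)-3,7-dimethylocta-2,6-dien-1-yl]sulfanyl}-1,3-benzothiazole
Conditions: 1,3-benzothiazole-2-thiol, PPh3, DIAD, THF, 0 °C → rt
Reagents that add atoms: 1,3-benzothiazole-2-thiol, Sc1nc2ccccc2s1
Why: Mitsunobu thioetherification at the primary allylic carbon (SN2, no allylic transposition, E olefin untouched).

Step 11
Reactants: 19 geranyl benzothiazolyl sulfide
Product: 20 2-{[(2E)-3,7-dimethylocta-2,6-dien-1-yl]sulfonyl}-1,3-benzothiazole
Conditions: (NH4)6Mo7O24·4H2O (10 mol %), 30% H2O2, EtOH, 0 °C → rt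
Reagents that add atoms: hydrogen peroxide, OO
Why: Molybdate-catalysed sulfide-to-sulfone oxidation is chemoselective for sulfur over the trisubstituted olefins.

Step 12
Reactants: 17 enal; 20 geranyl benzothiazolyl sulfone
Product: 21 methyl (1R,6R,5Z)-5-{1-[(tert-butyldiphenylsilyl)oxy]propan-2-ylidene}-2-oxo-6-[3-(pivaloyloxy)propyl]-1-[(3E,5Z,7E)-4,8,12-trimethyltrideca-3,5,7,11-tetraen-1-yl]cyclohexane-1-carboxylate
Conditions: 20 (1.3 equiv), NaN(SiMe3)2 (1.25 equiv), THF, −78 °C; then 17, −78 °C → rt, dark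
Reagents that add atoms: none
Why: Julia–Kocienski olefination; allylic benzothiazolyl sulfone anions add to enals to give the new disubstituted olefin (C16=C17) with a Z preference while both flanking E olefins are retained, and the aldehyde reacts in preference to the hindered ketone.

Step 13
Reactants: 21 triene keto ester
Product: 22 methyl (1R,2S,6R,5Z)-5-{1-[(tert-butyldiphenylsilyl)oxy]propan-2-ylidene}-2-hydroxy-2-methyl-6-[3-(pivaloyloxy)propyl]-1-[(3E,5Z,7E)-4,8,12-trimethyltrideca-3,5,7,11-tetraen-1-yl]cyclohexane-1-carboxylate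
Conditions: MeMgBr (3 equiv), CeCl3 (3 equiv), THF, −78 °C; NH4Cl at −78 °C
Reagents that add atoms: methylmagnesium bromide, C[Mg]Br
Why: Organocerium 1,2-addition (non-basic, ketone-selective over the hindered ester and the pivalate); axial approach is blocked by the syn-axial C6 side chain, so methyl enters from the face of the C12 chain and the C10 hydroxyl ends cis to both the ester (C26) and the C6 side chain.

Step 14
Reactants: 22 tertiary alcohol ester
Product: 23 (1S,2S,3R,4Z)-4-{1-[(tert-butyldiphenylsilyl)oxy]propan-2-ylidene}-2-(hydroxymethyl)-3-(3-hydroxypropyl)-1-methyl-2-[(3E,5Z,7E)-4,8,12-trimethyltrideca-3,5,7,11-tetraen-1-yl]cyclohexan-1-ol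
Conditions: LiAlH4 (5 equiv), THF, 0 °C → rt; aq. KNaC4H4O6
Reagents that add atoms: none
Why: Hydride reduction turns the methyl ester into the C26 CH2OH and cleaves the pivalate; the triene and the silyl ether are inert and no stereocenter is touched.

Step 15
Reactants: 23 silyl ether triol
Product: 24 (1S,2S,3R,4Z)-2-(hydroxymethyl)-4-(1-hydroxypropan-2-ylidene)-3-(3-hydroxypropyl)-1-methyl-2-[(3E,5Z,7E)-4,8,12-trimethyltrideca-3,5,7,11-tetraen-1-yl]cyclohexan-1-ol
Conditions: Bu4NF (1.5 equiv), THF, 0 °C → rt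
Reagents that add atoms: none
Why: Fluoride-induced desilylation of the primary allylic silyl ether; nothing else in the molecule responds.

Step 16
Reactants: 24 tetraol
Product: 25 (2Z)-2-{(2R,3S,4S)-4-hydroxy-3-(hydroxymethyl)-2-(3-hydroxypropyl)-4-methyl-3-[(3E,5Z,7E)-4,8,12-trimethyltrideca-3,5,7,11-tetraen-1-yl]cyclohexylidene}propanal
Conditions: MnO2 (20 equiv), CH2Cl2, rt, dark
Reagents that add atoms: none
Why: MnO2 oxidises only the allylic primary alcohol (C1) to the enal under neutral conditions, leaving the saturated primary and tertiary alcohols and all olefin geometries intact.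

**Compound list**

1 | pent-4-ynoic acid | C#CCCC(=O)O | starting material
2 | 6-hydroxyhex-4-ynoic acid | OCC#CCCC(=O)O | intermediate
3 | bromomagnesium (4Z)-4-(bromomagnesio)-6-(bromomagnesiooxy)-5-methylhex-4-enoate (Mg cis to CH2O) | C/C(CO[Mg]Br)=C(/[Mg]Br)CCC(=O)O[Mg]Br | intermediate (not isolated)
4 | (4Z)-6-hydroxy-4-iodo-5-methylhex-4-enoic acid | OC/C(C)=C(\I)CCC(=O)O | intermediate
5 | tert-butyldiphenylsilyl (4Z)-6-[(tert-butyldiphenylsilyl)oxy]-4-iodo-5-methylhex-4-enoate | CC(C)(C)[Si](c1ccccc1)(c1ccccc1)OC/C(C)=C(\I)CCC(=O)O[Si](c1ccccc1)(c1ccccc1)C(C)(C)C | intermediate (not isolated)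
6 | (4Z)-6-[(tert-butyldiphenylsilyl)oxy]-4-iodo-5-methylhex-4-enoic acid | CC(C)(C)[Si](c1ccccc1)(c1ccccc1)OC/C(C)=C(\I)CCC(=O)O | intermediate
7 | methyl hex-5-enoate | COC(=O)CCCC=C | starting material
8 | (4Z)-6-[(tert-butyldiphenylsilyl)oxy]-1-(imidazol-1-yl)-4-iodo-5-methylhex-4-en-1-one | CC(C)(C)[Si](c1ccccc1)(c1ccccc1)OC/C(C)=C(\I)CCC(=O)n1ccnc1 | intermediate (not isolated)
9 | methyl (6Z)-2-(but-3-en-1-yl)-8-[(tert-butyldiphenylsilyl)oxy]-6-iodo-7-methyl-3-oxooct-6-enoate (racemic at C2) | COC(=O)C(CCC=C)C(=O)CC/C(I)=C(\C)CO[Si](c1ccccc1)(c1ccccc1)C(C)(C)C | intermediate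
10 | butane-1,4-diol | OCCCCO | starting material
11 | 4-hydroxybutyl pivalate | CC(C)(C)C(=O)OCCCCO | intermediate
12 | 4-oxobutyl pivalate | CC(C)(C)C(=O)OCCCC=O | intermediate
13 | alkenylchromium dichloride from 9 (CrCl2 in place of I, same olefin geometry) | COC(=O)C(CCC=C)C(=O)CC/C([Cr](Cl)Cl)=C(\C)CO[Si](c1ccccc1)(c1ccccc1)C(C)(C)C | intermediate (not isolated)
14 | methyl (6Z)-2-(but-3-en-1-yl)-6-{1-[(tert-butyldiphenylsilyl)oxy]propan-2-ylidene}-7-hydroxy-3-oxo-10-(pivaloyloxy)decanoate (mixture at C2 and C7) | COC(=O)C(CCC=C)C(=O)CC/C(C(O)CCCOC(=O)C(C)(C)C)=C(\C)CO[Si](c1ccccc1)(c1ccccc1)C(C)(C)C | intermediate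
15 | methyl (1R,6R,5Z)-1-(but-3-en-1-yl)-5-{1-[(tert-butyldiphenylsilyl)oxy]propan-2-ylidene}-2-oxo-6-[3-(pivaloyloxy)propyl]cyclohexane-1-carboxylate | C=CCC[C@@]1(C(=O)OC)[C@H](CCCOC(=O)C(C)(C)C)/C(=C(/C)CO[Si](c2ccccc2)(c2ccccc2)C(C)(C)C)CCC1=O | intermediate
16 | methacrolein | CC(=C)C=O | starting material
17 | methyl (1R,6R,5Z)-5-{1-[(tert-butyldiphenylsilyl)oxy]propan-2-ylidene}-1-[(3E)-4-methyl-5-oxopent-3-en-1-yl]-2-oxo-6-[3-(pivaloyloxy)propyl]cyclohexane-1-carboxylate | O=C/C(C)=C/CC[C@@]1(C(=O)OC)[C@H](CCCOC(=O)C(C)(C)C)/C(=C(/C)CO[Si](c2ccccc2)(c2ccccc2)C(C)(C)C)CCC1=O | intermediate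
18 | geraniol, (2E)-3,7-dimethylocta-2,6-dien-1-ol | CC(C)=CCC/C(C)=C/CO | starting material
19 | 2-{[(2E)-3,7-dimethylocta-2,6-dien-1-yl]sulfanyl}-1,3-benzothiazole | CC(C)=CCC/C(C)=C/CSc1nc2ccccc2s1 | intermediate
20 | 2-{[(2E)-3,7-dimethylocta-2,6-dien-1-yl]sulfonyl}-1,3-benzothiazole | CC(C)=CCC/C(C)=C/CS(=O)(=O)c1nc2ccccc2s1 | intermediate
21 | methyl (1R,6R,5Z)-5-{1-[(tert-butyldiphenylsilyl)oxy]propan-2-ylidene}-2-oxo-6-[3-(pivaloyloxy)propyl]-1-[(3E,5Z,7E)-4,8,12-trimethyltrideca-3,5,7,11-tetraen-1-yl]cyclohexane-1-carboxylate | CC(C)=CCC/C(C)=C/C=C\C(C)=C\CC[C@@]1(C(=O)OC)[C@H](CCCOC(=O)C(C)(C)C)/C(=C(/C)CO[Si](c2ccccc2)(c2ccccc2)C(C)(C)C)CCC1=O | intermediate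
22 | methyl (1R,2S,6R,5Z)-5-{1-[(tert-butyldiphenylsilyl)oxy]propan-2-ylidene}-2-hydroxy-2-methyl-6-[3-(pivaloyloxy)propyl]-1-[(3E,5Z,7E)-4,8,12-trimethyltrideca-3,5,7,11-tetraen-1-yl]cyclohexane-1-carboxylate | CC(C)=CCC/C(C)=C/C=C\C(C)=C\CC[C@@]1(C(=O)OC)[C@H](CCCOC(=O)C(C)(C)C)/C(=C(/C)CO[Si](c2ccccc2)(c2ccccc2)C(C)(C)C)CC[C@]1(C)O | intermediate
23 | (1S,2S,3R,4Z)-4-{1-[(tert-butyldiphenylsilyl)oxy]propan-2-ylidene}-2-(hydroxymethyl)-3-(3-hydroxypropyl)-1-methyl-2-[(3E,5Z,7E)-4,8,12-trimethyltrideca-3,5,7,11-tetraen-1-yl]cyclohexan-1-ol | CC(C)=CCC/C(C)=C/C=C\C(C)=C\CC[C@@]1(CO)[C@H](CCCO)/C(=C(/C)CO[Si](c2ccccc2)(c2ccccc2)C(C)(C)C)CC[C@]1(C)O | intermediate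
24 | (1S,2S,3R,4Z)-2-(hydroxymethyl)-4-(1-hydroxypropan-2-ylidene)-3-(3-hydroxypropyl)-1-methyl-2-[(3E,5Z,7E)-4,8,12-trimethyltrideca-3,5,7,11-tetraen-1-yl]cyclohexan-1-ol | CC(C)=CCC/C(C)=C/C=C\C(C)=C\CC[C@@]1(CO)[C@H](CCCO)/C(=C(/C)CO)CC[C@]1(C)O | intermediate
25 | (2Z)-2-{(2R,3S,4S)-4-hydroxy-3-(hydroxymethyl)-2-(3-hydroxypropyl)-4-methyl-3-[(3E,5Z,7E)-4,8,12-trimethyltrideca-3,5,7,11-tetraen-1-yl]cyclohexylidene}propanal | CC(C)=CCC/C(C)=C/C=C\C(C)=C\CC[C@@]1(CO)[C@H](CCCO)/C(=C(/C)C=O)CC[C@]1(C)O | target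

**Count**

Total steps: 16. Longest linear sequence: 12 (steps 1, 2, 3, 4, 7, 8, 9, 12, 13, 14, 15, 16); steps 5–6 and 10–11 are side branches.

**Steps most likely to fail, each with a fallback**

Step 8 (cyclisation). The acid may not ionise 14 cleanly (diene formation by proton loss is the competitor), and the level and sense of enantiocontrol are untested. The fallback moves the stereocontrol from the counter-ion to a covalent auxiliary on the nucleophile and sets out from 14. Condensation with 1-phenylethylamine (enantiomer chosen for the drawn configuration of 15; toluene, 4 Å MS, cat. AcOH) gives the hydrogen-bonded methyl (2Z,6Z)-2-(but-3-en-1-yl)-6-{1-[(tert-butyldiphenylsilyl)oxy]propan-2-ylidene}-7-hydroxy-3-[(1-phenylethyl)amino]-10-(pivaloyloxy)dec-2-enoate F1. Triflic acid (10 mol %, CH2Cl2, −40 °C) then ionises the allylic alcohol, and the secondary enamine, a stronger π-nucleophile than the enol, attacks C6 through C11 on the face away from the phenyl-bearing N-substituent (auxiliary-controlled deracemising alkylation of the d'Angelo type, here with a cation as electrophile). Aqueous acetic acid hydrolyses the ketimine and the route is rejoined at 15.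

Step 12 (Z-selective olefination). The Z/E ratio at C16=C17 may be poor. The fallback forms the Z bond by a Wittig reaction and joins the fragments by cross-coupling; it sets out from 17. Stork–Zhao olefination (Ph3P=CHI from (iodomethyl)triphenylphosphonium iodide and NaN(SiMe3)2, THF/HMPA, −78 °C) gives methyl (1R,6R,5Z)-5-{1-[(tert-butyldiphenylsilyl)oxy]propan-2-ylidene}-1-[(3E,5Z)-6-iodo-4-methylhexa-3,5-dien-1-yl]-2-oxo-6-[3-(pivaloyloxy)propyl]cyclohexane-1-carboxylate F2. Separately, zirconium-catalysed methylalumination (Me3Al, Cp2ZrCl2) of purchased 6-methylhept-5-en-1-yne gives [(1E)-2,6-dimethylhepta-1,5-dien-1-yl]dimethylalane F3, which is borylated with i-PrOBpin to 2-[(1E)-2,6-dimethylhepta-1,5-dien-1-yl]-4,4,5,5-tetramethyl-1,3,2-dioxaborolane F4. Suzuki coupling of F2 with F4 (Pd(PPh3)4, aq. K3PO4, THF), which retains both olefin geometries, rejoins the route at 21.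

Step 13 (methyl addition). The two ketone faces are both hindered, so the methyl may enter from the wrong face, and the tertiary aldolate can undergo retro-aldol cleavage. The fallback builds C10 through an epoxide and sets out from 21. Corey–Chaykovsky reaction with dimethylsulfoxonium methylide (Me3S(O)I, NaH, DMSO/THF), whose reversible addition puts the new C–C bond in the less hindered position on the face remote from the C6 side chain, gives the spiro-epoxide of 21 at the ketone carbon (CH2 on the face of the C12 chain, O on the face of the ester; S at the spiro carbon) F5. LiAlH4 then opens the oxirane at CH2 (which becomes the C27 methyl), reduces the ester and cleaves the pivalate in one operation, rejoining the route at 23.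

**Further compounds**

F1 | step 8 | methyl (2Z,6Z)-2-(but-3-en-1-yl)-6-{1-[(tert-butyldiphenylsilyl)oxy]propan-2-ylidene}-7-hydroxy-3-[(1-phenylethyl)amino]-10-(pivaloyloxy)dec-2-enoate (from one enantiomer of the amine, whose configuration is not encoded in the SMILES) | COC(=O)/C(CCC=C)=C(\NC(C)c1ccccc1)CC/C(C(O)CCCOC(=O)C(C)(C)C)=C(\C)CO[Si](c1ccccc1)(c1ccccc1)C(C)(C)C
F2 | step 12 | methyl (1R,6R,5Z)-5-{1-[(tert-butyldiphenylsilyl)oxy]propan-2-ylidene}-1-[(3E,5Z)-6-iodo-4-methylhexa-3,5-dien-1-yl]-2-oxo-6-[3-(pivaloyloxy)propyl]cyclohexane-1-carboxylate | I/C=C\C(C)=C\CC[C@@]1(C(=O)OC)[C@H](CCCOC(=O)C(C)(C)C)/C(=C(/C)CO[Si](c2ccccc2)(c2ccccc2)C(C)(C)C)CCC1=O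
F3 | step 12 | [(1E)-2,6-dimethylhepta-1,5-dien-1-yl]dimethylalane | C[Al](C)/C=C(\C)CCC=C(C)C
F4 | step 12 | 2-[(1E)-2,6-dimethylhepta-1,5-dien-1-yl]-4,4,5,5-tetramethyl-1,3,2-dioxaborolane | CC(C)=CCC/C(C)=C/B1OC(C)(C)C(C)(C)O1
F5 | step 13 | spiro-epoxide of 21 at the ring ketone carbon (CH2 on the face of the C12 chain, O on the face of the ester; S at the spiro carbon) | CC(C)=CCC/C(C)=C/C=C\C(C)=C\CC[C@@]1(C(=O)OC)[C@H](CCCOC(=O)C(C)(C)C)/C(=C(/C)CO[Si](c2ccccc2)(c2ccccc2)C(C)(C)C)CC[C@@]13CO3
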